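**Strategy.** Everything rests on disconnecting the bond between the benzylic CH2 of guaiacyl ring A and C3 of the butyrolactone. The key step is a trans-selective alkylation of the lithium enolate of a fully elaborated (4R)-4-arylmethyl lactone with 4-(benzyloxy)-3-methoxybenzyl bromide: it unites the two advanced fragments and sets the C3 stereocentre in one operation, exploiting the acidity of the C3–H bond beside the lactone C2 carbonyl and the shielding of one enolate face by the C4 arylmethyl arm. In the precursor, the base-labile 2-aryl-3-hydroxy-1-oxopropyl chain on central ring B is stored as a 1,3-diol acetonide (a temporary 1,3-dioxane ring) built by an Evans syn-aldol reaction; hydrolysis, benzylic oxidation and debenzylation then finish the synthesis.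

Key step: step 10

Remark on the chemistry: in step 3 the (S,S)-Et-DuPhos ligand is assumed to deliver the (R)-acid; if the sense of induction is the opposite, the (R,R)-ligand is used instead.

Step 1
Reactants: 1 5-bromovanillin
Product: 2 4-(benzyloxy)-3-bromo-5-methoxybenzaldehyde
Conditions: BnBr, K2CO3, DMF, 60 °C
Reagents that add atoms: benzyl bromide BrCc1ccccc1
Why: Williamson ether synthesis; the phenoxide of 1 is the only nucleophile and is benzylated on oxygen.

Step 2
Reactants: 2 4-(benzyloxy)-3-bromo-5-methoxybenzaldehyde; 3 dimethyl succinate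
Product: 4 (3E)-4-[4-(benzyloxy)-3-bromo-5-methoxyphenyl]-3-(methoxycarbonyl)but-3-enoic acid
Conditions: NaOMe, MeOH, reflux; then aq. HCl
Reagents that add atoms: none
Why: Stobbe condensation; aldol addition of the succinate enolate, lactonisation and E1cB ring opening should give the arylidene half-ester with the free acid on the CH2 arm, the aryl bromide and benzyl ether being inert to methoxide.

Step 3
Reactants: 4 Stobbe half-ester
Product: 5 (3R)-4-[4-(benzyloxy)-3-bromo-5-methoxyphenyl]-3-(methoxycarbonyl)butanoic acid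
Conditions: H2 (5 bar), [Rh(cod)((S,S)-Et-DuPhos)]BF4 (1 mol %), NaOMe (10 mol %), MeOH, rt
Reagents that add atoms: none
Why: Rhodium-catalysed asymmetric hydrogenation of an itaconate-type half-ester: carboxylate and alkene chelate the metal, so the C2-symmetric bisphosphine selects one alkene face and sets the (R) centre, while the aryl bromide and benzyl ether are inert to the homogeneous catalyst.

Step 4
Reactants: 5 (R)-half-ester
Product: 7 (4R)-4-{[4-(benzyloxy)-3-bromo-5-methoxyphenyl]methyl}oxolan-2-one, via hydroxy acid 6 (not isolated)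
Conditions: LiBH4, THF, 0 °C to rt; then 2 M HCl, rt
Reagents that add atoms: none
Why: Chemoselective borohydride reduction: LiBH4 reduces the methyl ester but not the lithium carboxylate, and acidification closes the γ-lactone (lactonisation) without touching the stereocentre.

Step 5
Reactants: 7 lactone bromide; 8 (4R)-3-acetyl-4-benzyl-1,3-oxazolidin-2-one
Product: 11 (4R)-4-benzyl-3-{[2-(benzyloxy)-3-methoxy-5-{[(3R)-5-oxooxolan-3-yl]methyl}phenyl]acetyl}-1,3-oxazolidin-2-one, via lithium enolate 9 (not isolated), via zinc enolate 10 (not isolated)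
Conditions: 8 (1.5 equiv), LiN(SiMe3)2, THF, −78 °C; ZnCl2, −78 °C to rt; then 7, Pd(dba)2 (3 mol %), P(t-Bu)3 (3 mol %), rt to 50 °C
Reagents that add atoms: none
Why: Negishi-type palladium-catalysed α-arylation of a zinc imide enolate (oxidative addition of the aryl bromide to zerovalent palladium, transmetalation from zinc, reductive elimination); the weakly basic zinc enolate should leave the lactone and its stereocentre untouched, and the excess of 10 limits proton transfer to the more acidic product.

Step 6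
Reactants: 11 arylacetyl imide; 12 4-(benzyloxy)-3-methoxybenzaldehyde
Product: 15 (4R)-4-benzyl-3-[(2R,3R)-2-[2-(benzyloxy)-3-methoxy-5-{[(3R)-5-oxooxolan-3-yl]methyl}phenyl]-3-[4-(benzyloxy)-3-methoxyphenyl]-3-hydroxypropanoyl]-1,3-oxazolidin-2-one, via boron enolate 13 (not isolated), via boron aldolate 14 (not isolated)
Conditions: Bu2BOTf, iPr2NEt, CH2Cl2, −78 to 0 °C; then 12, −78 to 0 °C; then pH 7 buffer, MeOH, H2O2, 0 °C
Reagents that add atoms: none
Why: Evans syn-aldol reaction: soft enolisation gives the Z boron enolate 13, which reacts through a closed Zimmerman–Traxler chair in which the benzyl group of the (4R)-auxiliary blocks one enolate face, so the (2R,3R) syn adduct should form; the C2 centre set here becomes the (S) centre of the target after the change in CIP priorities, and the lactone is not enolised under these conditions.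

Step 7
Reactants: 15 aldol adduct
Product: 16 (4R)-4-({4-(benzyloxy)-3-[(1R,2S)-1-[4-(benzyloxy)-3-methoxyphenyl]-1,3-dihydroxypropan-2-yl]-5-methoxyphenyl}methyl)oxolan-2-one
Conditions: NaBH4, THF/H2O (4:1), 0 °C to rt
Reagents that add atoms: none
Why: Reductive cleavage of the N-acyl oxazolidinone: borohydride attacks the activated exocyclic imide carbonyl much faster than the lactone, releasing the auxiliary and the primary alcohol with the C2 centre retained.

Step 8
Reactants: 16 diol
Product: 17 (4R)-4-({4-(benzyloxy)-3-[(4R,5S)-4-[4-(benzyloxy)-3-methoxyphenyl]-2,2-dimethyl-1,3-dioxan-5-yl]-5-methoxyphenyl}methyl)oxolan-2-one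
Conditions: 2,2-dimethoxypropane, PPTS (cat.), CH2Cl2, rt
Reagents that add atoms: 2,2-dimethoxypropane COC(C)(C)OC
Why: Acetonide formation (acid-catalysed transketalisation) ties the 1,3-diol into a 1,3-dioxane, which removes both O–H acids and keeps the future ketone at the alcohol oxidation level for the basic key step.

Step 9
Reactants: 18 [4-(benzyloxy)-3-methoxyphenyl]methanol
Product: 19 4-(benzyloxy)-3-methoxybenzyl bromide
Conditions: PBr3, Et2O, 0 °C
Reagents that add atoms: phosphorus tribromide BrP(Br)Br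
Why: Conversion of a benzylic alcohol into the bromide with PBr3 (SN2 on the phosphite ester); the electron-rich bromide is used at once without purification.

Step 10
Reactants: 17 acetonide lactone; 19 4-(benzyloxy)-3-methoxybenzyl bromide
Product: 21 (3R,4R)-3-{[4-(benzyloxy)-3-methoxyphenyl]methyl}-4-({4-(benzyloxy)-3-[(4R,5S)-4-[4-(benzyloxy)-3-methoxyphenyl]-2,2-dimethyl-1,3-dioxan-5-yl]-5-methoxyphenyl}methyl)oxolan-2-one, via lithium enolate 20 (not isolated)
Conditions: LiN(SiMe3)2 (1.1 equiv), THF, −78 °C; then 19, DMPU, −78 to −40 °C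
Reagents that add atoms: none
Why: LiN(SiMe3)2 removes one of the two C3 protons (the only C–H acid left, since the acetonide masks both hydroxyls and the future ketone) to give lithium enolate 20, which attacks the benzylic bromide 19 at carbon in an SN2 displacement. The closest known reaction type is the diastereoselective alkylation of 4-substituted butyrolactone enolates with benzylic halides, the classical entry to trans-dibenzylbutyrolactone lignans. No ring is closed. The new C3 stereocentre is controlled by the existing C4 centre: the arylmethyl arm on C4 shields its own face of the planar five-membered enolate, so the electrophile should enter anti and give the trans (3R,4R) lactone. The selectivities needed are C- over O-alkylation and mono- over dialkylation, secured by a soft benzylic electrophile, only a slight excess of base at −78 °C with DMPU as cosolvent, and the hindered environment of the remaining C3–H in the product; the dioxane stereocentres carry no acidic C–H under these conditions and should be untouched.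

Step 11
Reactants: 21 alkylated acetonide
Product: 22 (3R,4R)-3-{[4-(benzyloxy)-3-methoxyphenyl]methyl}-4-({4-(benzyloxy)-3-[(1R,2S)-1-[4-(benzyloxy)-3-methoxyphenyl]-1,3-dihydroxypropan-2-yl]-5-methoxyphenyl}methyl)oxolan-2-one
Conditions: AcOH/THF/H2O (3:1:1), 45 °C
Reagents that add atoms: none
Why: Acid-catalysed acetal hydrolysis; in the aqueous medium any ionisation of the electron-rich benzylic carbinol is returned as the alcohol (its configuration is erased in the next step), and lactone and benzyl ethers are stable.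

Step 12
Reactants: 22 diol
Product: 23 (3R,4R)-3-{[4-(benzyloxy)-3-methoxyphenyl]methyl}-4-({4-(benzyloxy)-3-[(2S)-1-[4-(benzyloxy)-3-methoxyphenyl]-3-hydroxy-1-oxopropan-2-yl]-5-methoxyphenyl}methyl)oxolan-2-one
Conditions: DDQ (1.2 equiv), 1,4-dioxane, rt
Reagents that add atoms: none
Why: DDQ oxidation of an electron-rich benzylic alcohol (hydride abstraction from the carbinol C–H activated by the 4-alkoxyaryl ring) should give the aryl ketone while the primary aliphatic alcohol is untouched; the absence of base protects the now enolisable C2 centre.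

Step 13
Reactants: 23 tribenzyl ketone
Product: 24 (3R,4R)-3-[(4-hydroxy-3-methoxyphenyl)methyl]-4-({4-hydroxy-3-[(2S)-3-hydroxy-1-(4-hydroxy-3-methoxyphenyl)-1-oxopropan-2-yl]-5-methoxyphenyl}methyl)oxolan-2-one (CNP0191394.1)
Conditions: H2 (1 atm), Pd/C (10 wt %), EtOAc, rt
Reagents that add atoms: none
Why: Hydrogenolysis of the three aryl benzyl ethers on Pd/C under neutral conditions; the ring B phenol is released last and without acid or base, so the C2 centre next to the ketone, the β-hydroxy ketone and the trans lactone should survive, and the electron-rich aryl ketone is reduced much more slowly than the benzyl ethers are cleaved.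

**Compound list**

1 | 5-bromovanillin (3-bromo-4-hydroxy-5-methoxybenzaldehyde) | O=Cc1cc(OC)c(O)c(Br)c1 | starting material
2 | 4-(benzyloxy)-3-bromo-5-methoxybenzaldehyde | O=Cc1cc(OC)c(OCc2ccccc2)c(Br)c1 | intermediate
3 | dimethyl succinate | COC(=O)CCC(=O)OC | starting material
4 | (3E)-4-[4-(benzyloxy)-3-bromo-5-methoxyphenyl]-3-(methoxycarbonyl)but-3-enoic acid | OC(=O)C/C(C(=O)OC)=C\c1cc(OC)c(OCc2ccccc2)c(Br)c1 | intermediate
5 | (3R)-4-[4-(benzyloxy)-3-bromo-5-methoxyphenyl]-3-(methoxycarbonyl)butanoic acid | OC(=O)C[C@@H](Cc1cc(OC)c(OCc2ccccc2)c(Br)c1)C(=O)OC | intermediate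
6 | (3R)-4-[4-(benzyloxy)-3-bromo-5-methoxyphenyl]-3-(hydroxymethyl)butanoic acid (not isolated) | OC(=O)C[C@@H](Cc1cc(OC)c(OCc2ccccc2)c(Br)c1)CO | intermediate
7 | (4R)-4-{[4-(benzyloxy)-3-bromo-5-methoxyphenyl]methyl}oxolan-2-one | O=C1C[C@@H](Cc2cc(OC)c(OCc3ccccc3)c(Br)c2)CO1 | intermediate
8 | (4R)-3-acetyl-4-benzyl-1,3-oxazolidin-2-one | CC(=O)N1[C@H](Cc2ccccc2)COC1=O | starting material
9 | lithium enolate of 8 (not isolated) | C=C(O[Li])N1[C@H](Cc2ccccc2)COC1=O | intermediate
10 | chlorozinc enolate of 8 (not isolated) | C=C(O[Zn]Cl)N1[C@H](Cc2ccccc2)COC1=O | intermediate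
11 | (4R)-4-benzyl-3-{[2-(benzyloxy)-3-methoxy-5-{[(3R)-5-oxooxolan-3-yl]methyl}phenyl]acetyl}-1,3-oxazolidin-2-one | O=C1C[C@@H](Cc2cc(OC)c(OCc3ccccc3)c(CC(=O)N3[C@H](Cc4ccccc4)COC3=O)c2)CO1 | intermediate
12 | 4-(benzyloxy)-3-methoxybenzaldehyde | O=Cc1ccc(OCc2ccccc2)c(OC)c1 | starting material
13 | (Z)-dibutylboron enolate of 11 (not isolated) | CCCCB(CCCC)O/C(N1[C@H](Cc2ccccc2)COC1=O)=C\c1cc(C[C@H]2COC(=O)C2)cc(OC)c1OCc1ccccc1 | intermediate
14 | O-dibutylboryl aldolate of 15 (not isolated) | O=C1C[C@@H](Cc2cc(OC)c(OCc3ccccc3)c([C@@H](C(=O)N3[C@H](Cc4ccccc4)COC3=O)[C@@H](OB(CCCC)CCCC)c3ccc(OCc4ccccc4)c(OC)c3)c2)CO1 | intermediate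
15 | (4R)-4-benzyl-3-[(2R,3R)-2-[2-(benzyloxy)-3-methoxy-5-{[(3R)-5-oxooxolan-3-yl]methyl}phenyl]-3-[4-(benzyloxy)-3-methoxyphenyl]-3-hydroxypropanoyl]-1,3-oxazolidin-2-one | O=C1C[C@@H](Cc2cc(OC)c(OCc3ccccc3)c([C@@H](C(=O)N3[C@H](Cc4ccccc4)COC3=O)[C@@H](O)c3ccc(OCc4ccccc4)c(OC)c3)c2)CO1 | intermediate
16 | (4R)-4-({4-(benzyloxy)-3-[(1R,2S)-1-[4-(benzyloxy)-3-methoxyphenyl]-1,3-dihydroxypropan-2-yl]-5-methoxyphenyl}methyl)oxolan-2-one | O=C1C[C@@H](Cc2cc(OC)c(OCc3ccccc3)c([C@@H](CO)[C@@H](O)c3ccc(OCc4ccccc4)c(OC)c3)c2)CO1 | intermediate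
17 | (4R)-4-({4-(benzyloxy)-3-[(4R,5S)-4-[4-(benzyloxy)-3-methoxyphenyl]-2,2-dimethyl-1,3-dioxan-5-yl]-5-methoxyphenyl}methyl)oxolan-2-one | O=C1C[C@@H](Cc2cc(OC)c(OCc3ccccc3)c([C@H]5COC(C)(C)O[C@H]5c3ccc(OCc4ccccc4)c(OC)c3)c2)CO1 | intermediate
18 | [4-(benzyloxy)-3-methoxyphenyl]methanol | OCc1ccc(OCc2ccccc2)c(OC)c1 | starting material
19 | 4-(benzyloxy)-3-methoxybenzyl bromide | BrCc1ccc(OCc2ccccc2)c(OC)c1 | intermediate
20 | lithium enolate of 17 (not isolated) | [Li]OC1=C[C@@H](Cc2cc(OC)c(OCc3ccccc3)c([C@H]5COC(C)(C)O[C@H]5c3ccc(OCc4ccccc4)c(OC)c3)c2)CO1 | intermediate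
21 | (3R,4R)-3-{[4-(benzyloxy)-3-methoxyphenyl]methyl}-4-({4-(benzyloxy)-3-[(4R,5S)-4-[4-(benzyloxy)-3-methoxyphenyl]-2,2-dimethyl-1,3-dioxan-5-yl]-5-methoxyphenyl}methyl)oxolan-2-one | COc1cc(C[C@H]2C(=O)OC[C@@H]2Cc2cc(OC)c(OCc3ccccc3)c([C@H]5COC(C)(C)O[C@H]5c3ccc(OCc4ccccc4)c(OC)c3)c2)ccc1OCc1ccccc1 | intermediate
22 | (3R,4R)-3-{[4-(benzyloxy)-3-methoxyphenyl]methyl}-4-({4-(benzyloxy)-3-[(1R,2S)-1-[4-(benzyloxy)-3-methoxyphenyl]-1,3-dihydroxypropan-2-yl]-5-methoxyphenyl}methyl)oxolan-2-one | COc1cc(C[C@H]2C(=O)OC[C@@H]2Cc2cc(OC)c(OCc3ccccc3)c([C@@H](CO)[C@@H](O)c3ccc(OCc4ccccc4)c(OC)c3)c2)ccc1OCc1ccccc1 | intermediate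
23 | (3R,4R)-3-{[4-(benzyloxy)-3-methoxyphenyl]methyl}-4-({4-(benzyloxy)-3-[(2S)-1-[4-(benzyloxy)-3-methoxyphenyl]-3-hydroxy-1-oxopropan-2-yl]-5-methoxyphenyl}methyl)oxolan-2-one | COc1cc(C[C@H]2C(=O)OC[C@@H]2Cc2cc(OC)c(OCc3ccccc3)c([C@@H](CO)C(=O)c3ccc(OCc4ccccc4)c(OC)c3)c2)ccc1OCc1ccccc1 | intermediate
24 | (3R,4R)-3-[(4-hydroxy-3-methoxyphenyl)methyl]-4-({4-hydroxy-3-[(2S)-3-hydroxy-1-(4-hydroxy-3-methoxyphenyl)-1-oxopropan-2-yl]-5-methoxyphenyl}methyl)oxolan-2-one | COc1cc(C[C@H]2C(=O)OC[C@@H]2Cc2cc(OC)c(O)c([C@@H](CO)C(=O)c3ccc(O)c(OC)c3)c2)ccc1O | target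

**Totals.** Total step count: 13. Longest linear sequence: 12 steps (steps 1–8 and 10–13, from 5-bromovanillin); step 9 is a one-step side branch.

**Steps most likely to fail**

Step 5 (arylation of the zinc imide enolate). The arylacetyl imide product is more acidic than the N-acetyl imide, so proton transfer to the zinc enolate may stall the coupling or lead to a second arylation, and the N-acetyl imide enolate may collapse to a ketene on warming. The fallback sets out from 7 and builds the side arm at the ester level. A Negishi coupling of 7 with commercial (2-tert-butoxy-2-oxoethyl)zinc bromide (Pd(dba)2, P(t-Bu)3, THF, rt) should give the tert-butyl arylacetate F1. TFA in CH2Cl2 then gives the arylacetic acid F2. Activation with PivCl/Et3N gives the mixed pivalic anhydride F3, which is acylated onto (4R)-4-benzyl-1,3-oxazolidin-2-one in the presence of LiCl. The fallback comes back to the route at 11.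

Step 7 (reductive removal of the auxiliary). In the basic borohydride medium the benzylic α-carbon may partly epimerise before the acyl group is cleaved, and hydride may also attack the lactone. The fallback sets out from 15 and separates cleavage from reduction. LiOH/H2O2 in THF/H2O at 0 °C, followed by acidification (which recloses any opened lactone), should give the β-hydroxy acid F4. BH3·SMe2 in THF then reduces the carboxylic acid but not the lactone. The fallback comes back to the route at 16.

Step 12 (selective benzylic oxidation). Chemoselectivity may be lost, with oxidation at the benzylic CH2 groups of the dibenzyl lactone or at the primary alcohol, and the acidic hydroquinone may promote dehydration or enolisation of the β-hydroxy ketone. The fallback sets out from 22 and differentiates the two hydroxyls by protection. TBSCl/imidazole in CH2Cl2 at 0 °C should silylate only the primary alcohol to give the silyl ether F5. Dess–Martin periodinane buffered with NaHCO3 then oxidises the secondary alcohol to the silyloxy ketone F6. HF·pyridine in THF/pyridine at 0 °C removes the silyl group under non-basic conditions. The fallback comes back to the route at 23.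

**Further compounds**

F1 | step 5 | tert-butyl [2-(benzyloxy)-3-methoxy-5-{[(3R)-5-oxooxolan-3-yl]methyl}phenyl]acetate | O=C1C[C@@H](Cc2cc(OC)c(OCc3ccccc3)c(CC(=O)OC(C)(C)C)c2)CO1
F2 | step 5 | [2-(benzyloxy)-3-methoxy-5-{[(3R)-5-oxooxolan-3-yl]methyl}phenyl]acetic acid | O=C1C[C@@H](Cc2cc(OC)c(OCc3ccccc3)c(CC(=O)O)c2)CO1
F3 | step 5 | mixed anhydride of F2 and pivalic acid | O=C1C[C@@H](Cc2cc(OC)c(OCc3ccccc3)c(CC(=O)OC(=O)C(C)(C)C)c2)CO1
F4 | step 7 | (2R,3R)-2-[2-(benzyloxy)-3-methoxy-5-{[(3R)-5-oxooxolan-3-yl]methyl}phenyl]-3-[4-(benzyloxy)-3-methoxyphenyl]-3-hydroxypropanoic acid | O=C1C[C@@H](Cc2cc(OC)c(OCc3ccccc3)c([C@@H](C(=O)O)[C@@H](O)c3ccc(OCc4ccccc4)c(OC)c3)c2)CO1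
F5 | step 12 | primary tert-butyldimethylsilyl ether of diol 22 | COc1cc(C[C@H]2C(=O)OC[C@@H]2Cc2cc(OC)c(OCc3ccccc3)c([C@@H](CO[Si](C)(C)C(C)(C)C)[C@@H](O)c3ccc(OCc4ccccc4)c(OC)c3)c2)ccc1OCc1ccccc1
F6 | step 12 | tert-butyldimethylsilyl ether of ketone 23 | COc1cc(C[C@H]2C(=O)OC[C@@H]2Cc2cc(OC)c(OCc3ccccc3)c([C@@H](CO[Si](C)(C)C(C)(C)C)C(=O)c3ccc(OCc4ccccc4)c(OC)c3)c2)ccc1OCc1ccccc1
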